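Ring B is closed last by forming the C7–C8 bond: in a samarium Barbier cyclisation a primary C7 alkylsamarium adds to the C8 methyl ketone, which creates the tertiary carbinol C8 and the trans-decalin in one operation. The step exploits ring A, whose trans-diequatorial C5 (2-iodoethyl) and C10 (C9 arm) substituents hold C7 within reach of the C8 carbonyl. The precursor is a monocyclic iodo diketone that already carries the polyene chain; its C9 and quaternary C10 centres come from an acyclic Ireland–Claisen rearrangement, and ring A from an epoxide–allylsilane closure that also delivers the C3 oxygen and the two-carbon C6–C7 arm.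

Key step: step 13

Remark: atom numbers follow the polypodane (labdane-type) numbering of the target: ring A = C1–C5 and C10, ring B = C5–C10, side chain from C11.
Remark: the L-fructose-derived enantiomer of the Shi ketone is assumed to give the (S)-epoxide; if the sense is opposite, the D-fructose-derived ketone is used.

Step 1
Reactants: 1 methyl (2E)-geranate
Product: 2 methyl (2E,6S)-6,7-epoxygeranate
Conditions: Shi ketone (L-fructose-derived, 0.3 equiv), KHSO5 (Oxone), K2CO3, Bu4NHSO4, MeCN/dimethoxymethane/aq. buffer pH 10.5, 0 °C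
Reagents that add atoms: potassium peroxymonosulfate, [K+].[O-]S(=O)(=O)OO
Why: Shi epoxidation: the chiral dioxirane formed from the ketone and KHSO5 should oxidise only the electron-rich 6,7-alkene (the enoate alkene is deactivated) through the spiro transition state, which sets the (S)-configured epoxide carbon that later becomes C3.

Step 2
Reactants: 2 methyl (2E,6S)-6,7-epoxygeranate
Product: 4 (E)-alpha-silyl enone, via lithium enolate of the silyl ketone 3 (not isolated)
Conditions: Me3SiCH2Li (2.2 equiv), pentane/THF, −78 °C; AcOH (2.2 equiv), −78 °C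
Reagents that add atoms: (trimethylsilyl)methyllithium, C[Si](C)(C)C[Li]
Why: Nucleophilic acyl substitution of the ester by the α-silyl organolithium, in which the second equivalent converts the α-silyl ketone into its enolate 3 and so prevents a second addition; the cold acidic quench should return ketone 4 with silicon and the (E)-enone intact.

Step 3
Reactants: 4 (E)-alpha-silyl enone
Product: 5 (2S)-beta-hydroxysilane allylic carbinol
Conditions: (S)-2-methyl-CBS-oxazaborolidine (0.2 equiv), BH3·SMe2, THF, −30 °C; MeOH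
Reagents that add atoms: none
Why: Corey–Bakshi–Shibata reduction: the ketone should bind the oxazaborolidine–borane complex with the trisubstituted alkenyl group as the large substituent, so hydride is delivered to one face and the (2S)-carbinol is set, the centre that later relays its chirality to C10.

Step 4
Reactants: 6 (2E,6E)-farnesyl bromide; 7 3-chloropropan-1-ol
Product: 9 (5E,9E)-6,10,14-trimethylpentadeca-5,9,13-trien-1-ol, via chloromagnesium 3-(chloromagnesio)propan-1-olate 8 (not isolated)
Conditions: 7, i-PrMgCl (1 equiv), THF, −20 °C; Mg, reflux; then 6, Li2CuCl4 (3 mol %), THF, −40 → 0 °C; 1 M aq. HCl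
Reagents that add atoms: none
Why: Copper-catalysed sp3–sp3 cross-coupling of a primary allylic bromide with an alkyl Grignard reagent (the hydroxyl masked as its magnesium alkoxide), which should take place at the primary carbon without allylic transposition and keep both (E)-alkenes.

Step 5
Reactants: 9 (5E,9E)-6,10,14-trimethylpentadeca-5,9,13-trien-1-ol
Product: 10 (5E,9E)-6,10,14-trimethylpentadeca-5,9,13-trienoic acid
Conditions: TEMPO (0.2 equiv), PhI(OAc)2 (2.2 equiv), MeCN/H2O, rt
Reagents that add atoms: water, O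
Why: Oxoammonium (TEMPO) oxidation with PhI(OAc)2 in aqueous acetonitrile should take the primary alcohol through the aldehyde hydrate to the carboxylic acid without touching the trisubstituted alkenes.

Step 6
Reactants: 5 (2S)-beta-hydroxysilane allylic carbinol; 10 (5E,9E)-6,10,14-trimethylpentadeca-5,9,13-trienoic acid
Product: 11 allylic ester of 5 and 10
Conditions: DCC, DMAP (0.1 equiv), CH2Cl2, 0 °C → rt
Reagents that add atoms: none
Why: Steglich esterification through the acylpyridinium ion acylates the secondary allylic alcohol under neutral conditions, so the epoxide, the β-hydroxysilane unit (no Peterson elimination) and the carbinol configuration should be preserved.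

Step 7
Reactants: 11 allylic ester of 5 and 10
Product: 14 (2R,3S)-allylsilane epoxy acid, via ketene trimethylsilyl acetal 12 (not isolated), via trimethylsilyl ester 13 (not isolated)
Conditions: LiN(i-Pr)2 (1.2 equiv), THF/HMPA, −78 °C; Me3SiCl; −78 → 50 °C; then MeOH/H2O
Reagents that add atoms: none
Why: Ireland–Claisen rearrangement: enolisation in THF/HMPA should give ketene acetal 12 with the C11 chain cis to the silyloxy group, and the chair transition state with the CH2SiMe3 group equatorial transfers the carbinol chirality to the new C9–C10 bond, setting C9 (R), the quaternary C10 (S) and the (E)-allylsilane in one event.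

Step 8
Reactants: 14 (2R,3S)-allylsilane epoxy acid
Product: 16 allylsilane epoxy methyl ketone, via dilithium gem-diolate 15 (not isolated)
Conditions: MeLi (2.5 equiv), Et2O, 0 °C → rt; H2O, 0 °C
Reagents that add atoms: methyllithium, [Li]C
Why: Addition of MeLi to the lithium carboxylate should stop at the dilithium gem-diolate 15, which gives the methyl ketone only on aqueous work-up (ketone synthesis from a carboxylic acid), while the trisubstituted epoxide and the allylsilane are inert at this temperature.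

Step 9
Reactants: 16 allylsilane epoxy methyl ketone
Product: 17 ring-A hydroxy ketone with C5 vinyl group
Conditions: BF3·OEt2 (1.1 equiv), CH2Cl2, −78 °C; aq. NaHCO3
Reagents that add atoms: none
Why: Lewis acid-promoted epoxide–allylsilane cyclisation (cation–olefin closure terminated by an allylsilane, an intramolecular Hosomi–Sakurai-type alkylation): C5 attacks the tertiary epoxide carbon C4 anti to the departing oxygen through a chair with the C10 methyl axial and the C9 arm, the incipient vinyl group and the C3 oxygen equatorial, which should set C5 (hydrogen anti to the C10 methyl), keep the (3S)-oxygen and release the vinyl arm C6=C7 by loss of silicon.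

Step 10
Reactants: 17 ring-A hydroxy ketone with C5 vinyl group
Product: 18 ring-A vinyl diketone
Conditions: Dess–Martin periodinane, NaHCO3, CH2Cl2, rt
Reagents that add atoms: none
Why: Dess–Martin oxidation converts the hindered secondary C3 carbinol into the ketone under buffered, non-enolising conditions, so C9 next to the C8 carbonyl should not epimerise and the alkenes are untouched.

Step 11
Reactants: 18 ring-A vinyl diketone
Product: 20 ring-A diketone with 2-hydroxyethyl arm, via catechol alkylboronate 19 (not isolated)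
Conditions: catecholborane (2 equiv), RhCl(PPh3)3 (3 mol %), THF, 0 °C → rt; then NaBO3·4H2O, THF/H2O, rt
Reagents that add atoms: sodium perborate, [Na+].[O-]OB=O
Why: Rhodium-catalysed hydroboration with catecholborane adds boron to the terminal carbon of the monosubstituted alkene only (anti-Markovnikov), leaving the trisubstituted alkenes and both ketones untouched, and perborate oxidation of boronate 19 with retention gives the primary alcohol at C7.

Step 12
Reactants: 20 ring-A diketone with 2-hydroxyethyl arm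
Product: 21 ring-A diketone with 2-iodoethyl arm
Conditions: I2, PPh3, imidazole, CH2Cl2, 0 °C
Reagents that add atoms: iodine, II
Why: Appel reaction: the alkoxyphosphonium ion of the primary alcohol is displaced by iodide in an SN2 step under nearly neutral conditions that both ketones tolerate.

Step 13
Reactants: 21 ring-A diketone with 2-iodoethyl arm
Product: 24 (5R,8R,9R,10S)-8-hydroxypolypoda-13E,17E,21-trien-3-one, via alkylsamarium diiodide 22 (not isolated), via samarium alkoxide 23 (not isolated)
Conditions: SmI2 (2.5 equiv), HMPA, THF, −78 → 0 °C; then H2O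
Reagents that add atoms: none
Why: Two SmI2 reduce the primary iodide to the alkylsamarium 22, which adds intramolecularly to the C8 methyl ketone to give the samarium alkoxide 23 (samarium Barbier cyclisation; the closest known type is the SmI2-promoted cyclisation of ω-iodo ketones to cycloalkanols). Ring B closes in a 6-exo-trig mode onto the carbonyl group. The new stereocentre C8 is controlled by a chair transition state locked by the equatorial C5 and C10 arms of ring A and the equatorial C11 chain at C9: the HMPA-ligated samarium that bridges C7 and the carbonyl oxygen should stay on the open α-periphery, away from the axial C10 methyl, which puts oxygen equatorial (8α) and the small methyl axial (8β). The step needs chemoselectivity for C8 over the C3 carbonyl; C3 is flanked by the quaternary C4 and can be reached by C7 only after ring A inverts and places the C9 arm axial, whereas C8 is reached through an all-equatorial chair. The iodide is reduced much faster than either dialkyl ketone, so ketyl pathways should not compete.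

Compound list
1 | methyl (2E)-3,7-dimethylocta-2,6-dienoate (methyl geranate) | COC(=O)/C=C(\C)CCC=C(C)C | starting material
2 | methyl (2E)-5-[(2S)-3,3-dimethyloxiran-2-yl]-3-methylpent-2-enoate | COC(=O)/C=C(\C)CC[C@@H]1OC1(C)C | intermediate
3 | lithium enolate of 4 (lithium (3E)-6-[(2S)-3,3-dimethyloxiran-2-yl]-4-methyl-1-(trimethylsilyl)hexa-1,3-dien-2-olate) | C[Si](C)(C)C=C(O[Li])/C=C(\C)CC[C@@H]1OC1(C)C | intermediate
4 | (3E)-6-[(2S)-3,3-dimethyloxiran-2-yl]-4-methyl-1-(trimethylsilyl)hex-3-en-2-one | C[Si](C)(C)CC(=O)/C=C(\C)CC[C@@H]1OC1(C)C | intermediate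
5 | (2S,3E)-6-[(2S)-3,3-dimethyloxiran-2-yl]-4-methyl-1-(trimethylsilyl)hex-3-en-2-ol | C[Si](C)(C)C[C@@H](O)/C=C(\C)CC[C@@H]1OC1(C)C | intermediate
6 | (2E,6E)-farnesyl bromide | CC(C)=CCC/C(C)=C/CC/C(C)=C/CBr | starting material
7 | 3-chloropropan-1-ol | OCCCCl | starting material
8 | chloromagnesium 3-(chloromagnesio)propan-1-olate | Cl[Mg]CCCO[Mg]Cl | intermediate
9 | (5E,9E)-6,10,14-trimethylpentadeca-5,9,13-trien-1-ol | CC(C)=CCC/C(C)=C/CC/C(C)=C/CCCCO | intermediate
10 | (5E,9E)-6,10,14-trimethylpentadeca-5,9,13-trienoic acid | CC(C)=CCC/C(C)=C/CC/C(C)=C/CCCC(O)=O | intermediate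
11 | (2S,3E)-6-[(2S)-3,3-dimethyloxiran-2-yl]-4-methyl-1-(trimethylsilyl)hex-3-en-2-yl (5E,9E)-6,10,14-trimethylpentadeca-5,9,13-trienoate | CC(C)=CCC/C(C)=C/CC/C(C)=C/CCCC(=O)O[C@H](C[Si](C)(C)C)/C=C(\C)CC[C@@H]1OC1(C)C | intermediate
12 | ketene trimethylsilyl acetal of 11, C11 chain cis to OSiMe3 | CC(C)=CCC/C(C)=C/CC/C(C)=C/CC/C=C(\O[Si](C)(C)C)O[C@H](C[Si](C)(C)C)/C=C(\C)CC[C@@H]1OC1(C)C | intermediate
13 | trimethylsilyl ester of 14 | CC(C)=CCC/C(C)=C/CC/C(C)=C/CC[C@@H](C(=O)O[Si](C)(C)C)[C@@](/C=C/C[Si](C)(C)C)(C)CC[C@@H]1OC1(C)C | intermediate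
14 | (2R,3S,4E)-3-{2-[(2S)-3,3-dimethyloxiran-2-yl]ethyl}-3-methyl-2-[(3E,7E)-4,8,12-trimethyltrideca-3,7,11-trien-1-yl]-6-(trimethylsilyl)hex-4-enoic acid | CC(C)=CCC/C(C)=C/CC/C(C)=C/CC[C@@H](C(O)=O)[C@@](/C=C/C[Si](C)(C)C)(C)CC[C@@H]1OC1(C)C | intermediate
15 | dilithium gem-diolate formed from 14 and MeLi | CC(C)=CCC/C(C)=C/CC/C(C)=C/CC[C@@H](C(C)(O[Li])O[Li])[C@@](/C=C/C[Si](C)(C)C)(C)CC[C@@H]1OC1(C)C | intermediate
16 | (3R,4S,5E)-4-{2-[(2S)-3,3-dimethyloxiran-2-yl]ethyl}-4-methyl-3-[(3E,7E)-4,8,12-trimethyltrideca-3,7,11-trien-1-yl]-7-(trimethylsilyl)hept-5-en-2-one | CC(C)=CCC/C(C)=C/CC/C(C)=C/CC[C@@H](C(C)=O)[C@@](/C=C/C[Si](C)(C)C)(C)CC[C@@H]1OC1(C)C | intermediate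
17 | (3R,6E,10E)-3-[(1S,2R,4S)-2-ethenyl-4-hydroxy-1,3,3-trimethylcyclohexyl]-7,11,15-trimethylhexadeca-6,10,14-trien-2-one | CC(C)=CCC/C(C)=C/CC/C(C)=C/CC[C@@H](C(C)=O)[C@@]1(C)CC[C@H](O)C(C)(C)[C@@H]1C=C | intermediate
18 | (3R,6E,10E)-3-[(1S,2R)-2-ethenyl-1,3,3-trimethyl-4-oxocyclohexyl]-7,11,15-trimethylhexadeca-6,10,14-trien-2-one | CC(C)=CCC/C(C)=C/CC/C(C)=C/CC[C@@H](C(C)=O)[C@@]1(C)CCC(=O)C(C)(C)[C@@H]1C=C | intermediate
19 | catechol boronate of 20 (B on C7) | CC(C)=CCC/C(C)=C/CC/C(C)=C/CC[C@@H](C(C)=O)[C@@]1(C)CCC(=O)C(C)(C)[C@@H]1CCB2Oc3ccccc3O2 | intermediate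
20 | (3R,6E,10E)-3-[(1S,2R)-2-(2-hydroxyethyl)-1,3,3-trimethyl-4-oxocyclohexyl]-7,11,15-trimethylhexadeca-6,10,14-trien-2-one | CC(C)=CCC/C(C)=C/CC/C(C)=C/CC[C@@H](C(C)=O)[C@@]1(C)CCC(=O)C(C)(C)[C@@H]1CCO | intermediate
21 | (3R,6E,10E)-3-[(1S,2R)-2-(2-iodoethyl)-1,3,3-trimethyl-4-oxocyclohexyl]-7,11,15-trimethylhexadeca-6,10,14-trien-2-one | CC(C)=CCC/C(C)=C/CC/C(C)=C/CC[C@@H](C(C)=O)[C@@]1(C)CCC(=O)C(C)(C)[C@@H]1CCI | intermediate
22 | C7 alkylsamarium diiodide from 21 | CC(C)=CCC/C(C)=C/CC/C(C)=C/CC[C@@H](C(C)=O)[C@@]1(C)CCC(=O)C(C)(C)[C@@H]1CC[Sm](I)I | intermediate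
23 | samarium diiodide alkoxide of 24 | CC(C)=CCC/C(C)=C/CC/C(C)=C/CC[C@@H]1[C@@]2(C)CCC(=O)C(C)(C)[C@@H]2CC[C@@]1(C)O[Sm](I)I | intermediate
24 | (4aS,5R,6R,8aR)-6-hydroxy-1,1,4a,6-tetramethyl-5-[(3E,7E)-4,8,12-trimethyltrideca-3,7,11-trien-1-yl]octahydronaphthalen-2(1H)-one, i.e. (5R,8R,9R,10S)-8-hydroxypolypoda-13E,17E,21-trien-3-one | CC(C)=CCC/C(C)=C/CC/C(C)=C/CC[C@@H]1[C@@]2(C)CCC(=O)C(C)(C)[C@@H]2CC[C@@]1(C)O | target

Total steps: 13. Longest linear sequence: 11 steps (steps 1–3 and 6–13); steps 4 and 5 make the chain acid 10 in a side branch.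

Steps most likely to fail

1. Step 13 (key step). What may go wrong: low facial discrimination at the C8 carbonyl (the methyl group taking the equatorial site gives the C8 epimer), protonation of the C7 organosamarium, or its addition to the C3 carbonyl. Fallback, from 20 back to 24: a polarity-reversed, non-reductive closure of the same bond. Dess–Martin oxidation of 20 would give the keto aldehyde (3R,6E,10E)-7,11,15-trimethyl-3-[(1S,2R)-1,3,3-trimethyl-4-oxo-2-(2-oxoethyl)cyclohexyl]hexadeca-6,10,14-trien-2-one F1. Hydrazine hydrate should condense with the aldehyde only and give the hydrazone of F1 F2. With [Ru(p-cymene)Cl2]2, 1,2-bis(dimethylphosphino)ethane and K3PO4 in THF at 45 °C the hydrazone acts as a C7 carbanion equivalent, adds to the C8 carbonyl through a ruthenium-bound six-membered transition state and loses N2 (Wolff–Kishner-type carbonyl addition), which gives 24 directly. The C3 carbonyl never meets a reductant, and the metal again sits on the periphery between C7 and the C8 oxygen.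

2. Step 9. What may go wrong: the Lewis acid diverts the epoxide into a 1,2-hydride shift (isopropyl ketone) or protodesilylates the allylsilane before the crowded C4–C5 bond forms, or the closure runs through the chair with the C9 arm axial (C5 epimer). Fallback, from 2 back to 17: the same bond made by a radical instead of a cation. PhSCH2Li (thioanisole, n-BuLi, DABCO) would convert 2 into (3E)-6-[(2S)-3,3-dimethyloxiran-2-yl]-4-methyl-1-(phenylsulfanyl)hex-3-en-2-one F3. CBS reduction as in step 3 gives the (2S)-carbinol of F3 F4, and Steglich esterification with 10 gives the ester of F4 and 10 F5. Ireland–Claisen rearrangement as in step 7, with t-BuMe2SiCl as the trap, gives the tert-butyldimethylsilyl ester of the (2R,3S)-acid carrying an allyl phenyl sulfide F6. Cp2TiCl (from Cp2TiCl2 and Mn, THF, rt) opens the epoxide homolytically to the tertiary C4 radical, which adds 6-exo to C5 of the allyl sulfide and expels the phenylthiyl radical; K2CO3/MeOH work-up then gives (2R,5E,9E)-2-[(1S,2R,4S)-2-ethenyl-4-hydroxy-1,3,3-trimethylcyclohexyl]-6,10,14-trimethylpentadeca-5,9,13-trienoic acid F7. MeLi (3.5 equiv, Et2O) converts F7 into 17.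

3. Step 3. What may go wrong: weak discrimination between the alkenyl and CH2SiMe3 flanks of the ketone (low enantiomeric purity) and 1,3-migration of silicon to oxygen in 4 during the reduction. Fallback, from 4 back to 5: non-selective 1,2-reduction with i-Bu2AlH (toluene, −78 °C) to (3E)-6-[(2S)-3,3-dimethyloxiran-2-yl]-4-methyl-1-(trimethylsilyl)hex-3-en-2-ol as both C2 epimers F8. Sharpless kinetic resolution (Ti(OiPr)4, L-(+)-diisopropyl tartrate, t-BuOOH, 4 Å molecular sieves, CH2Cl2, −20 °C) should then epoxidise the (2R)-epimer to (1R)-1-[(2S,3S)-3-{2-[(2S)-3,3-dimethyloxiran-2-yl]ethyl}-3-methyloxiran-2-yl]-2-(trimethylsilyl)ethan-1-ol F9 and leave 5 unchanged for separation.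

Further compounds
F1 | step 13 | (3R,6E,10E)-7,11,15-trimethyl-3-[(1S,2R)-1,3,3-trimethyl-4-oxo-2-(2-oxoethyl)cyclohexyl]hexadeca-6,10,14-trien-2-one | CC(C)=CCC/C(C)=C/CC/C(C)=C/CC[C@@H](C(C)=O)[C@@]1(C)CCC(=O)C(C)(C)[C@@H]1CC=O
F2 | step 13 | hydrazone of the aldehyde group of F1 | CC(C)=CCC/C(C)=C/CC/C(C)=C/CC[C@@H](C(C)=O)[C@@]1(C)CCC(=O)C(C)(C)[C@@H]1C/C=N/N
F3 | step 9 | (3E)-6-[(2S)-3,3-dimethyloxiran-2-yl]-4-methyl-1-(phenylsulfanyl)hex-3-en-2-one | O=C(CSc1ccccc1)/C=C(\C)CC[C@@H]1OC1(C)C
F4 | step 9 | (2S,3E)-6-[(2S)-3,3-dimethyloxiran-2-yl]-4-methyl-1-(phenylsulfanyl)hex-3-en-2-ol | O[C@H](CSc1ccccc1)/C=C(\C)CC[C@@H]1OC1(C)C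
F5 | step 9 | (2S,3E)-6-[(2S)-3,3-dimethyloxiran-2-yl]-4-methyl-1-(phenylsulfanyl)hex-3-en-2-yl (5E,9E)-6,10,14-trimethylpentadeca-5,9,13-trienoate | CC(C)=CCC/C(C)=C/CC/C(C)=C/CCCC(=O)O[C@H](CSc1ccccc1)/C=C(\C)CC[C@@H]1OC1(C)C
F6 | step 9 | tert-butyldimethylsilyl (2R,3S,4E)-3-{2-[(2S)-3,3-dimethyloxiran-2-yl]ethyl}-3-methyl-6-(phenylsulfanyl)-2-[(3E,7E)-4,8,12-trimethyltrideca-3,7,11-trien-1-yl]hex-4-enoate | CC(C)=CCC/C(C)=C/CC/C(C)=C/CC[C@@H](C(=O)O[Si](C)(C)C(C)(C)C)[C@@](/C=C/CSc1ccccc1)(C)CC[C@@H]1OC1(C)C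
F7 | step 9 | (2R,5E,9E)-2-[(1S,2R,4S)-2-ethenyl-4-hydroxy-1,3,3-trimethylcyclohexyl]-6,10,14-trimethylpentadeca-5,9,13-trienoic acid | CC(C)=CCC/C(C)=C/CC/C(C)=C/CC[C@@H](C(O)=O)[C@@]1(C)CC[C@H](O)C(C)(C)[C@@H]1C=C
F8 | step 3 | (3E)-6-[(2S)-3,3-dimethyloxiran-2-yl]-4-methyl-1-(trimethylsilyl)hex-3-en-2-ol, both C2 epimers | C[Si](C)(C)CC(O)/C=C(\C)CC[C@@H]1OC1(C)C
F9 | step 3 | (1R)-1-[(2S,3S)-3-{2-[(2S)-3,3-dimethyloxiran-2-yl]ethyl}-3-methyloxiran-2-yl]-2-(trimethylsilyl)ethan-1-ol | C[Si](C)(C)C[C@H](O)[C@@H]1O[C@@]1(C)CC[C@@H]2OC2(C)C
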